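The earlier runs and the new flask were computed with made-up constants, noise included.

The amounts of X were what I had to go on: as a percent of the D charged, X was still creeping up through Thursday's run, so I took its last two readings, at 15.0 min and 25.0 min, which average 63.4%, while in Friday's run X levelled off, reading about 67.8% from 8.00 min on.

| setting | Thursday's | Friday's | violet | teal |
|---|---|---|---|---|
| D | 0.050 M | 0.20 M | 0.10 M | 0.10 M |
| temperature | 105 °C | 118 °C | 110 °C | 125 °C |
| remark | run made earlier | run made earlier |  |  |
| time |  |  | 20 min | 20 min |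

| Thursday's: time / min | Thursday's: X / % | Friday's: time / min | Friday's: X / % |
|---|---|---|---|
| 2.00 | 51.3 | 4.00 | 64.5 |
| 3.00 | 59.2 | 8.00 | 68.1 |
| 5.00 | 60.1 | 12.0 | 68.2 |
| 8.00 | 60.4 | 15.0 | 67.3 |
| 15.0 | 63.8 | 20.0 | 67.3 |
| 25.0 | 63.0 | 25.0 | 68.1 |

(scatter of a reading: 1 percentage point)

- a species is counted by the D in it: one E or Q counts as two
- amounts and yields of X count Q too
- what was read earlier has a scatter of 1 percentage point, one standard deviation
- steps that have been proposed: D <-> X; D <-> J; D <-> Z; 2 D -> E; D + X <-> Q
- in an amount of X, one Q counts as one X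

- which of the two there is more of at the end, violet (J / X)
- which of the two there is more of at the end, teal (J / X)
- X at the end, in percent of the D charged, violet
- X at the end, in percent of the D charged, teal

I took the even case as my zero: with D, X, J and Z equally favoured, X would hold a quarter, odds of 0.333 against the rest. Thursday's odds were 1.73 and Friday's 2.11, both higher than that zero.

Those runs differed in charge and in temperature, so I solved two extremes. If charge alone mattered, violet and teal would share the geometric mean of the odds, since 0.10 M lies midway between the charges on a log scale, and X would stand at 65.6%. If temperature alone mattered, the tilt came to 18.5 kJ mol⁻¹; this tilt, R times the change in ln(odds) per change in reciprocal temperature, is an apparent van 't Hoff enthalpy. It put violet at 65.2% and teal at 69.9%.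

I leaned to the temperature end. D <-> X, D <-> J and D <-> Z each turn one molecule into one, so [D] cancels from their ratios, and Q is counted within X anyway. With X above half, I expected more X than J in both flasks.

The forecast gave violet 64.5% and teal 67.5%, with X ahead of J in both and teal “less certain”.

Violet gave 64.9% of X against 13.6% of J, and teal 70.8% against 12.0%.

    D ⇌ X (K = 11.0, k = 1.20 min⁻¹, Ea = 107 kJ mol⁻¹, ΔH = 16.0 kJ mol⁻¹)
    D ⇌ J (K = 2.30, k = 0.450 min⁻¹, Ea = 93.0 kJ mol⁻¹, ΔH = 0 kJ mol⁻¹)
    D ⇌ Z (K = 2.30, k = 0.260 min⁻¹, Ea = 111 kJ mol⁻¹, ΔH = −19.0 kJ mol⁻¹)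
    2 D → E (k = 0.120 M⁻¹ min⁻¹, Ea = 98.0 kJ mol⁻¹)
    D + X ⇌ Q, settled at all times (K = 4.30 M⁻¹, ΔH = −10.0 kJ mol⁻¹)
    (constants at 110 °C)

Starting from Thursday's run, changing the amount of D to teal's left X at 62.9%, while changing the temperature took it to 71.4%. The tilt, carried from violet's 64.9% up to teal's temperature, gave 69.7%. Carried down from teal's 70.8% to the same flask at 100 °C, it gave 62.5%, and that flask held 60.5%.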